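**Retrosynthetic overview**
- The target is a 17-membered 1,5,9,13-tetraaza lactam. Its only stereocentre, ring carbon C8, carries the undecyl chain, the N9-methyl nitrogen and the C7H2–C6(=O) arm. C8 is cut into dodecanal (C8 and the chain), a secondary N-methylamine (N9 with C10–C12 as a silyloxypropyl arm) and trimethylsilylacetylene (C7 and C6), joined by an enantioselective three-component coupling.
- The alkyne terminus is then raised to the N5–C6 amide by rhodium-catalysed anti-Markovnikov oxidative amidation with a Boc-protected N5–N1–N13 triamine arm. The arm comes from N,N'-dimethylbutane-1,4-diamine by mono-Boc protection, cyanoethylation and nitrile hydrogenation.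
- Ring formation: the single ring is closed last, at C12–N13, by intramolecular N-alkylation of the freed methylamine with the 3-chloropropyl arm under high dilution.

Key step: step 2

Remark (assumption): the sense of induction of CuBr/Quinap with the unsymmetrical N-methyl amine is taken to be the same as with dibenzylamine, so (S)-Quinap is chosen for the R amine. If a correlation showed the opposite sense, (R)-Quinap would be used with no other change.

**Route**

Step 1
Reactants: 1 3-(methylamino)propan-1-ol
Product: 2 3-(tert-butyldimethylsilyloxy)-N-methylpropan-1-amine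
Conditions: TBSCl, imidazole, CH2Cl2, 0 °C to rt; aqueous NaHCO3 work-up
Reagents that add atoms: tert-butyldimethylsilyl chloride, CC(C)(C)[Si](C)(C)Cl
Why: O-silylation of the alcohol through the N-silylimidazolium species; any N-silylated amine is hydrolysed on aqueous work-up, so only the silyl ether should remain.

Step 2
Reactants: 2 3-(tert-butyldimethylsilyloxy)-N-methylpropan-1-amine; 3 dodecanal; 4 trimethylsilylacetylene
Product: 6 (R)-N-[3-(tert-butyldimethylsilyloxy)propyl]-N-methyl-1-(trimethylsilyl)tetradec-1-yn-3-amine, via iminium ion 5 (not isolated)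
Conditions: CuBr (5 mol %), (S)-Quinap (5.5 mol %), 4 Å MS, toluene, rt
Reagents that add atoms: none
Why: Aldehyde 3 and amine 2 condense to iminium ion 5 (in equilibrium with its enamine), while CuBr bound to the P,N-ligand turns alkyne 4 into a monovalent copper acetylide that adds to one enantioface of 5, so the C3–N and C3–C2 bonds of 6 form in one flask. The closest known reaction type is the copper-catalysed enantioselective three-component propargylamine synthesis (A3 coupling) of aliphatic aldehydes, secondary amines and trimethylsilylacetylene. No ring is closed in this step. The new stereocentre is under catalyst control alone: the (S)-Quinap copper acetylide is expected to deliver the alkynyl group so as to give the R amine. The step needs enantioface selectivity and clean iminium formation; the unbranched aldehyde and the bulky silylalkyne are the partners that respond best to this catalyst, and the silyl ether keeps the hydroxyl from closing a cyclic N,O-acetal onto the iminium ion. Self-condensation of 3 should be held back by the sieves and the low temperature.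

Step 3
Reactants: 6 (R)-N-[3-(tert-butyldimethylsilyloxy)propyl]-N-methyl-1-(trimethylsilyl)tetradec-1-yn-3-amine
Product: 7 (R)-N-[3-(tert-butyldimethylsilyloxy)propyl]-N-methyltetradec-1-yn-3-amine
Conditions: K2CO3 (0.2 equiv), MeOH, rt
Reagents that add atoms: none
Why: Base-catalysed methanolysis of the alkynyl C–Si bond (protodesilylation), which should leave the primary TBS ether and the propargylic stereocentre untouched.

Step 4
Reactants: 8 N,N'-dimethylbutane-1,4-diamine
Product: 9 tert-butyl N-methyl-N-[4-(methylamino)butyl]carbamate
Conditions: Boc2O (0.3 equiv, slow addition), CH2Cl2, 0 °C; excess 8 removed by aqueous wash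
Reagents that add atoms: di-tert-butyl dicarbonate, CC(C)(C)OC(=O)OC(=O)OC(C)(C)C
Why: Carbamate formation (Boc protection) run with the diamine in excess so that statistics favour the mono-carbamate, which is separated from 8 by extraction.

Step 5
Reactants: 9 tert-butyl N-methyl-N-[4-(methylamino)butyl]carbamate
Product: 10 tert-butyl N-{4-[(2-cyanoethyl)(methyl)amino]butyl}-N-methylcarbamate
Conditions: acrylonitrile (1.2 equiv), MeOH, rt
Reagents that add atoms: acrylonitrile, C=CC#N
Why: Aza-Michael addition of the free secondary amine to acrylonitrile, the usual three-carbon extension of polyamines; the carbamate nitrogen is not nucleophilic.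

Step 6
Reactants: 10 tert-butyl N-{4-[(2-cyanoethyl)(methyl)amino]butyl}-N-methylcarbamate
Product: 11 tert-butyl N-{4-[(3-aminopropyl)(methyl)amino]butyl}-N-methylcarbamate
Conditions: H2 (4 bar), Raney Ni, 7 M NH3 in MeOH, rt
Reagents that add atoms: none
Why: Heterogeneous hydrogenation of the nitrile to the primary amine, with ammonia suppressing secondary-amine formation and the Boc group inert.

Step 7
Reactants: 7 (R)-N-[3-(tert-butyldimethylsilyloxy)propyl]-N-methyltetradec-1-yn-3-amine; 11 tert-butyl N-{4-[(3-aminopropyl)(methyl)amino]butyl}-N-methylcarbamate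
Product: 12 tert-butyl N-{4-[(3-{[(3R)-3-{[3-(tert-butyldimethylsilyloxy)propyl](methyl)amino}tetradecanoyl]amino}propyl)(methyl)amino]butyl}-N-methylcarbamate
Conditions: [Rh(cod)Cl]2 (2.5 mol %), P(4-FC6H4)3 (10 mol %), 4-picoline N-oxide (1.5 equiv), 11 (1.3 equiv), MeCN, 60 °C
Reagents that add atoms: 4-methylpyridine N-oxide, Cc1cc[n+]([O-])cc1
Why: Anti-Markovnikov oxidative amidation of a terminal alkyne: the alkyne should isomerise on monovalent rhodium to a vinylidene whose α-carbon takes oxygen from the N-oxide, and the resulting metal-bound ketene is captured by the primary amine of 11, so the amide forms under near-neutral conditions without a β-amino aldehyde or activated ester that could lose the amine by elimination, and the C3 stereocentre is not involved.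

Step 8
Reactants: 12 tert-butyl N-{4-[(3-{[(3R)-3-{[3-(tert-butyldimethylsilyloxy)propyl](methyl)amino}tetradecanoyl]amino}propyl)(methyl)amino]butyl}-N-methylcarbamate
Product: 13 (3R)-3-[(3-hydroxypropyl)(methyl)amino]-N-(3-{methyl[4-(methylamino)butyl]amino}propyl)tetradecanamide trihydrochloride
Conditions: 3 M HCl in MeOH, rt; evaporation
Reagents that add atoms: hydrogen chloride, Cl
Why: Acidolysis of the Boc carbamate and acid-catalysed methanolysis of the TBS ether in one operation, the product being kept as its trihydrochloride for direct chlorination.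

Step 9
Reactants: 13 (3R)-3-[(3-hydroxypropyl)(methyl)amino]-N-(3-{methyl[4-(methylamino)butyl]amino}propyl)tetradecanamide trihydrochloride
Product: 14 (3R)-3-[(3-chloropropyl)(methyl)amino]-N-(3-{methyl[4-(methylamino)butyl]amino}propyl)tetradecanamide trihydrochloride
Conditions: SOCl2 (3 equiv), CHCl3, 0 °C to 50 °C; evaporation
Reagents that add atoms: thionyl chloride, O=S(Cl)Cl
Why: Deoxychlorination of the primary alcohol through its chlorosulfite; protonation shields all three amines from the reagent and from premature alkylation, and the secondary amide should not react at this temperature.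

Step 10
Reactants: 14 (3R)-3-[(3-chloropropyl)(methyl)amino]-N-(3-{methyl[4-(methylamino)butyl]amino}propyl)tetradecanamide trihydrochloride
Product: 16 (8R)-1,9,13-trimethyl-8-undecyl-1,5,9,13-tetraazacycloheptadecan-6-one, via free-base chloro amine 15 (not isolated)
Conditions: K2CO3 (10 equiv), MeCN, 80 °C; 14 in DMF added by syringe pump, final concentration about 1 mM
Reagents that add atoms: none
Why: Intramolecular SN2 N-alkylation (macrocyclisation at C12–N13, 17-membered ring) of the liberated secondary methylamine by the primary chloride, favoured over oligomerisation by slow addition into high dilution; the stereocentre is remote from the reacting atoms and the tertiary amine product needs no deprotection.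

**Compound list**
1 | 3-(methylamino)propan-1-ol | CNCCCO | starting material
2 | 3-(tert-butyldimethylsilyloxy)-N-methylpropan-1-amine | CNCCCO[Si](C)(C)C(C)(C)C | intermediate
3 | dodecanal | CCCCCCCCCCCC=O | starting material
4 | trimethylsilylacetylene | C#C[Si](C)(C)C | starting material
5 | iminium ion from 2 and 3, N-dodecylidene-N-methyl-3-(tert-butyldimethylsilyloxy)propan-1-aminium (not isolated) | CCCCCCCCCCCC=[N+](C)CCCO[Si](C)(C)C(C)(C)C | intermediate
6 | (R)-N-[3-(tert-butyldimethylsilyloxy)propyl]-N-methyl-1-(trimethylsilyl)tetradec-1-yn-3-amine | CCCCCCCCCCC[C@H](C#C[Si](C)(C)C)N(C)CCCO[Si](C)(C)C(C)(C)C | intermediate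
7 | (R)-N-[3-(tert-butyldimethylsilyloxy)propyl]-N-methyltetradec-1-yn-3-amine | CCCCCCCCCCC[C@H](C#C)N(C)CCCO[Si](C)(C)C(C)(C)C | intermediate
8 | N,N'-dimethylbutane-1,4-diamine | CNCCCCNC | starting material
9 | tert-butyl N-methyl-N-[4-(methylamino)butyl]carbamate | CNCCCCN(C)C(=O)OC(C)(C)C | intermediate
10 | tert-butyl N-{4-[(2-cyanoethyl)(methyl)amino]butyl}-N-methylcarbamate | N#CCCN(C)CCCCN(C)C(=O)OC(C)(C)C | intermediate
11 | tert-butyl N-{4-[(3-aminopropyl)(methyl)amino]butyl}-N-methylcarbamate | NCCCN(C)CCCCN(C)C(=O)OC(C)(C)C | intermediate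
12 | tert-butyl N-{4-[(3-{[(3R)-3-{[3-(tert-butyldimethylsilyloxy)propyl](methyl)amino}tetradecanoyl]amino}propyl)(methyl)amino]butyl}-N-methylcarbamate | CCCCCCCCCCC[C@H](CC(=O)NCCCN(C)CCCCN(C)C(=O)OC(C)(C)C)N(C)CCCO[Si](C)(C)C(C)(C)C | intermediate
13 | (3R)-3-[(3-hydroxypropyl)(methyl)amino]-N-(3-{methyl[4-(methylamino)butyl]amino}propyl)tetradecanamide trihydrochloride | CCCCCCCCCCC[C@H](CC(=O)NCCCN(C)CCCCNC)N(C)CCCO.Cl.Cl.Cl | intermediate
14 | (3R)-3-[(3-chloropropyl)(methyl)amino]-N-(3-{methyl[4-(methylamino)butyl]amino}propyl)tetradecanamide trihydrochloride | CCCCCCCCCCC[C@H](CC(=O)NCCCN(C)CCCCNC)N(C)CCCCl.Cl.Cl.Cl | intermediate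
15 | (3R)-3-[(3-chloropropyl)(methyl)amino]-N-(3-{methyl[4-(methylamino)butyl]amino}propyl)tetradecanamide, free base (not isolated) | CCCCCCCCCCC[C@H](CC(=O)NCCCN(C)CCCCNC)N(C)CCCCl | intermediate
16 | (8R)-1,9,13-trimethyl-8-undecyl-1,5,9,13-tetraazacycloheptadecan-6-one | CCCCCCCCCCC[C@@H]1CC(=O)NCCCN(C)CCCCN(C)CCCN1C | target

**Step count**
Total: 10 steps. Longest linear sequence: 7 steps (steps 1, 2, 3, 7, 8, 9, 10; the arm branch through steps 4, 5, 6 and then 7–10 is equally long).

**Steps most likely to fail**

Step 2. The small, unsymmetrical N-methyl amine gives an iminium ion with less steric bias than dibenzylamine, so facial discrimination by the Quinap copper acetylide may be insufficient, and enamine-mediated self-condensation of the aldehyde may compete. The fallback replaces catalyst control by auxiliary control; it sets out from dodecanal 3 and comes back at 6. Condensation of 3 with (R)-tert-butanesulfinamide (CuSO4, CH2Cl2) should give (R,E)-N-dodecylidene-2-methylpropane-2-sulfinamide F1. Addition of (trimethylsilyl)ethynylmagnesium bromide in CH2Cl2 at −78 °C, expected to run through the magnesium-chelated chair transition state, should give (R)-2-methyl-N-[(3R)-1-(trimethylsilyl)tetradec-1-yn-3-yl]propane-2-sulfinamide F2. The minor diastereomer is removable by chromatography; if the addition followed the open pathway instead, the (S)-auxiliary would be used. HCl in MeOH then frees (R)-1-(trimethylsilyl)tetradec-1-yn-3-amine F3. Reductive amination with commercial 3-(tert-butyldimethylsilyloxy)propanal (NaBH(OAc)3, DCE) gives (R)-N-[3-(tert-butyldimethylsilyloxy)propyl]-1-(trimethylsilyl)tetradec-1-yn-3-amine F4, and reductive methylation (aqueous CH2O, NaBH(OAc)3) returns 6.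

Step 7. The polyamine partner and the propargylic amine may bind and deactivate rhodium, vinylidene formation next to the hindered amine may be slow, and direct anti-Markovnikov hydroamination may compete with oxygen transfer. The fallback replaces the catalytic oxidation by a stoichiometric one; it sets out from silylalkyne 6 (step 3 is then not needed) and comes back at 12. Hydroboration of 6 with dicyclohexylborane (THF, 0 °C) places boron on the silicon-bearing carbon to give dicyclohexyl[(1Z,3R)-3-{[3-(tert-butyldimethylsilyloxy)propyl](methyl)amino}-1-(trimethylsilyl)tetradec-1-en-1-yl]borane F5, which is not isolated. Oxidation with NaOH/H2O2 carries it through to (3R)-3-{[3-(tert-butyldimethylsilyloxy)propyl](methyl)amino}tetradecanoic acid F6. Carbodiimide coupling of F6 with amine 11 (EDC·HCl, HOBt, CH2Cl2) gives 12.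

Step 10. Intermolecular alkylation to oligomers and quaternisation of the tertiary amines may outrun closure of the 17-membered ring. The fallback closes the same C12–N13 bond by reductive amination instead of substitution; it sets out from 12 and comes back at 16. TBAF in THF removes only the silyl ether to give tert-butyl N-{4-[(3-{[(3R)-3-[(3-hydroxypropyl)(methyl)amino]tetradecanoyl]amino}propyl)(methyl)amino]butyl}-N-methylcarbamate F7. Swern oxidation gives tert-butyl N-methyl-N-{4-[methyl(3-{[(3R)-3-[methyl(3-oxopropyl)amino]tetradecanoyl]amino}propyl)amino]butyl}carbamate F8. TFA in CH2Cl2 removes the Boc group to give (3R)-N-(3-{methyl[4-(methylamino)butyl]amino}propyl)-3-[methyl(3-oxopropyl)amino]tetradecanamide F9, kept as its trifluoroacetate and not isolated. Dilution to about 1 mM in DCE and treatment with NaBH(OAc)3 should close the ring by intramolecular reductive amination to 16.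

**Further compounds**
F1 | step 2 | (R,E)-N-dodecylidene-2-methylpropane-2-sulfinamide | CCCCCCCCCCC/C=N/[S@](=O)C(C)(C)C
F2 | step 2 | (R)-2-methyl-N-[(3R)-1-(trimethylsilyl)tetradec-1-yn-3-yl]propane-2-sulfinamide | CCCCCCCCCCC[C@H](C#C[Si](C)(C)C)N[S@](=O)C(C)(C)C
F3 | step 2 | (R)-1-(trimethylsilyl)tetradec-1-yn-3-amine | CCCCCCCCCCC[C@H](C#C[Si](C)(C)C)N
F4 | step 2 | (R)-N-[3-(tert-butyldimethylsilyloxy)propyl]-1-(trimethylsilyl)tetradec-1-yn-3-amine | CCCCCCCCCCC[C@H](C#C[Si](C)(C)C)NCCCO[Si](C)(C)C(C)(C)C
F5 | step 7 | dicyclohexyl[(1Z,3R)-3-{[3-(tert-butyldimethylsilyloxy)propyl](methyl)amino}-1-(trimethylsilyl)tetradec-1-en-1-yl]borane | CCCCCCCCCCC[C@H](/C=C(/B(C1CCCCC1)C1CCCCC1)[Si](C)(C)C)N(C)CCCO[Si](C)(C)C(C)(C)C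
F6 | step 7 | (3R)-3-{[3-(tert-butyldimethylsilyloxy)propyl](methyl)amino}tetradecanoic acid | CCCCCCCCCCC[C@H](CC(=O)O)N(C)CCCO[Si](C)(C)C(C)(C)C
F7 | step 10 | tert-butyl N-{4-[(3-{[(3R)-3-[(3-hydroxypropyl)(methyl)amino]tetradecanoyl]amino}propyl)(methyl)amino]butyl}-N-methylcarbamate | CCCCCCCCCCC[C@H](CC(=O)NCCCN(C)CCCCN(C)C(=O)OC(C)(C)C)N(C)CCCO
F8 | step 10 | tert-butyl N-methyl-N-{4-[methyl(3-{[(3R)-3-[methyl(3-oxopropyl)amino]tetradecanoyl]amino}propyl)amino]butyl}carbamate | CCCCCCCCCCC[C@H](CC(=O)NCCCN(C)CCCCN(C)C(=O)OC(C)(C)C)N(C)CCC=O
F9 | step 10 | (3R)-N-(3-{methyl[4-(methylamino)butyl]amino}propyl)-3-[methyl(3-oxopropyl)amino]tetradecanamide | CCCCCCCCCCC[C@H](CC(=O)NCCCN(C)CCCCNC)N(C)CCC=O
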